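## Structural features

The target, methyl (1S,4R,5S,9R,10S)-1-acetoxylabda-8(17),12E,14-trien-19-oate, is a labdane of the antipodal (ent) series: a trans-fused decalin in which ring A (C1 to C5 and C10) and ring B (C5 to C10) share the C5–C10 bond. Ring A carries the C1 acetate and, at C4, a methyl group and the axial methyl ester C19, while ring B carries the exocyclic C8=C17 methylene and, at C9, the six-carbon (E)-3-methylpenta-2,4-dienyl chain C11–C16. The five stereocentres form two contiguous runs, C4–C5–C10 and C1–C10–C9, which meet at quaternary C10; C4 is quaternary as well, its ester is syn-diaxial to the C20 methyl, and the equatorial C1 acetoxy group is cis to C20 and peri to the equatorial C9 chain. Fragile elements are the terminal conjugated diene (acid, radicals, hydrogenation, E/Z drift), the exocyclic alkene (acid moves it into the ring), the C9 centre for as long as C8 is a carbonyl, and the acetate beside a methyl ester (base). The real difficulty is to set the two quaternary centres C4 and C10 on either side of C5 in one absolute sense, to place oxygen at C1 next to C10, and to bring the C9 chain cis to C20 although the C20 methyl steers reagents to the opposite face. The key step uses the fact that C19–C4(CH3)–C5–C6 is a cis-2-methylsuccinic unit at the acid and aldehyde oxidation levels (C6 being the carbon that later closes ring B) and that the C1 oxygen is 1,4 to C4 across ring A. Ring A is therefore the cyclohexene that forms from a 2-oxy-diene (C10, C1, C2, C3) and the C4=C5 bond of an α-methylbutenolide whose acetal carbon, the future C6, carries the chirality.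

## Logic of the disconnections

27 to 26 to 25. The C1–O acyl bond and then the C1–H bond are removed. An acetate would not survive the bases used earlier, and a C1 carbonyl is what the ring A construction delivers, so C1 stays at the ketone level until the decalin is rigid and needs no protecting group. The forward reduction of 25 must deliver hydride along the axial path, anti to C20, and leave C19 alone.

25 to 24. The C8=C17 bond is cut to a C8 carbonyl. This carbonyl is the one that closes ring B and activates C9 earlier, so it costs nothing extra. The forward step must methylenate C8 and spare the more hindered C1 carbonyl of 24, without base, because C9 is epimerisable.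

24 to 22. Only the C9–H bond is cut and re-formed on the other face. This accepts that the chain will first arrive trans to C20 and moves the correction to a compound without ring double bonds. The forward step needs the equatorial chain to be the favoured epimer under reversible enolisation.

22 to 20. The C3–H and C6–H bonds are removed, which restores the C2=C3 and C6=C7 double bonds. These enones are what make C9 the only position that a kinetic base attacks, so they are kept until the chain is in place. The forward conjugate reduction must spare the terminal diene and the ester.

20 to 16 and 18. The C9–C11 bond is cut and the whole side chain leaves as 18, which removes six carbons and the E alkene in one operation. In 16 the C1 enone has no enolisable position and the C8 enone has C9–H2 as its only α′ site; the γ-hydrogen at C5 is the one competitor. The forward alkylation therefore needs irreversible, kinetic enolisation.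

16 to 13, 13 to 12. The C6=C7 bond and the C19–OCH3 bond are cut (retro-aldol condensation combined with re-closure of C19 and C6 into the acyl acetal). Ring B disappears and C6 returns to the masked aldehyde that carries the auxiliary. The forward step has to open a hindered lactone with methoxide and let the C7 enolate reach C6 before C5, then alpha to an aldehyde, can epimerise. 13 to 12 only changes C8=O back into a terminal alkene.

12 to 10. The C9–C10 bond is cut to 11 and allyl bromide, which removes the second quaternary centre. The C2=C3 bond of 10 exists for this step: with C4 quaternary, C10–H is the only hydrogen an amide base can take. The forward alkylation must occur on the convex face, anti to C6 and C19.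

10 to 9. C2=C3 is returned to the C1 silyl enol ether, an oxidation-level change only. It requires a dehydrogenation that starts from the enol ether regiochemistry left by the cycloaddition.

9 to 6 and 8. C3–C4 and C5–C10 are cut in a retro-Diels–Alder sense. Ring A, C4, C5, the absolute configuration and the oxidation levels of C19 and C6 all come from two compounds of five and six skeletal carbons. The forward step needs para regiochemistry, attack anti to the alkoxy group, and enough reactivity from an α-substituted dienophile.

6 to 3 and 4, 3 to 1, 8 to 7, 18 to 17. The acetal C–O bond is cut to bring chirality from the pool, and one acetal epimer must be obtained pure. 3 goes back to 1 by an oxidative ring cleavage that fixes the methyl position. 8 loses its O–Si bond to give 7. 18 goes back to 17 by a C–Br cut with allylic shift, which must give the E geometry.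

## Other disconnections considered

Alternative 1: The cut is C10–C20; the angular methyl is added last to a Δ5(10)-octalin through a temporary silicon bridge from the C1 oxygen. Forward, the (bromomethyl)dimethylsilyl ether A1 would be treated with Bu3SnH and a radical initiator. The silylmethyl radical closes 5-exo onto C10, the tertiary C5 radical takes hydrogen from the face away from the new ring, and siloxane A2 results. Protodesilylation would later turn C20 into a methyl group and free the C1 hydroxyl.
- In favour: the tether forces C20 onto the face of the C1 oxygen, so the cis C1–O/C20 relationship follows from ring size and not from reagent approach. On this point the alternative is better than the chosen plan, which sets C10 (step 6) and C1 (step 14) in two separate substrate-controlled steps. The neutral radical conditions tolerate esters and ketals at least as well as enolate chemistry.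
- Against: the step forms one C–C bond and no carbocycle. A1 already contains both rings, the C4 quaternary centre and the C1 carbinol in enantiopure form, so the hard part moves into its preparation, with nothing in the tether to control C4. Hydrogen transfer to C5 must occur beside fully substituted C4. After the ketal of A2 is removed, enolisation would prefer C7, so the C9 chain would still need an unsaturation strategy like that of steps 8 to 12.
- Comparison: mechanistically the two are comparably reliable. Structurally the chosen cycloaddition is more convergent. In step economy the chosen plan is ahead, because silylation, cyclisation and desilylation with stoichiometric tin buy one methyl group.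

Alternative 2: The cut is C5–C10 across a ten-membered ring. Forward, A3 (a cyclodecene 1,10-epoxide with an allylsilane built on the ring C4=C5 bond) would be treated with Et2AlCl. The epoxide ionises at the more substituted C10, the allylsilane attacks through C5 with loss of silicon, and trans-decalinol A4 forms with an exocyclic methylene at C4.
- In favour: the C5–C10 bond, quaternary C10, the trans ring fusion and the C1 carbinol arise in one stereospecific step coded by the epoxide and alkene geometries. The C1 oxygen arrives correctly oriented and needs no late reduction, which is better than the chosen plan. The number of stereocentres made in the key step (three) equals that of the chosen cycloaddition.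
- Against: A3 is a strained medium ring with a ring-trans trisubstituted alkene and a trans epoxide that must be made in one enantiomeric form without a directing hydroxyl. It has several conformers, of which only one leads to the trans-fused product. Its assembly by macrocyclisation would cost more steps than ring A does here. A4 lacks the C4 quaternary centre: the methylene must become CH3 plus an axial ester by hydroboration, oxidation and an enolate methylation whose facial outcome is not assured. C8 and C9 are no further advanced than in the chosen route.
- Comparison: mechanistically the cationic anti opening is as well founded as the cycloaddition. Structurally it leaves C4 unsolved, which the chosen plan settles in the key step. In step economy it is less convergent and longer.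

Alternative 3: The cut is C8–C9. Forward, A5 (ring A with a 3-oxobutyl arm on C5 and an E-acrylate arm on C10) would be reduced with SmI2. The C8 ketyl adds 6-exo to C9 and protonation of the ester enolate gives A6, with a tertiary C8 alcohol and a CH2CO2CH3 arm.
- In favour: ring B and C9 are formed together, and C9 should emerge with the arm equatorial and anti to the samarium-bound oxygen. No inversion is needed, which is better than the alkylation and epimerisation of steps 10 and 12. The conditions are mild and esters survive.
- Against: the tertiary alcohol of A6 must be dehydrated toward C17 and not into the ring, which simple reagents do not do reliably. The two-carbon arm must be taken to the aldehyde level and olefinated to an E diene, which is four or five further steps with a second geometry problem. C9 is neopentylic, which slows the radical addition and leaves room for ketone reduction or pinacol coupling. A5 already holds C1, C4, C5 and C10, so this alternative does not replace the ring A construction and would have to be fed by a step like the chosen cycloaddition.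
- Comparison: structurally both plans leave oxygen at C8 after ring closure, so they are equal on that point. Mechanistically the ketyl addition is as credible as the aldol closure of step 8. In step economy the chosen plan is shorter, because it converts the C8 oxygen into the exocyclic alkene in one regiochemically unambiguous step and brings the whole chain in one alkylation.

Key step: step 4

Remark on the chemistry: labdane numbering is used throughout, α and β refer to the usual drawing with ring A on the left, in which C20 of this ent-labdane is α, the hydroxybutenolide is made by furan photooxygenation because hydride reduction of citraconic anhydride is not expected to differentiate its two carbonyls cleanly, and the adduct is oxidised, not hydrolysed, so that C10 is the only enolisable carbon at the allylation.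

## Steps

Step 1
Reactants: 1 3-methylfuran-2-carboxylic acid
Product: 3 5-hydroxy-3-methylfuran-2(5H)-one (racemic lactol), via furan endoperoxide 2 (not isolated)
Conditions: O2, visible light, methylene blue (C16H18ClN3S, cat.), MeOH, 0 °C
Reagents that add atoms: dioxygen, O=O
Why: Sensitised singlet-oxygen [4+2] addition across C2 and C5 of the furan gives endoperoxide 2, which collapses with loss of CO2 (furan photooxygenation); the carboxyl-bearing ring carbon becomes the lactone carbonyl, so the methyl group can only end alpha to it and the other ring CH becomes the lactol carbon.

Step 2
Reactants: 3 5-hydroxy-3-methylfuran-2(5H)-one; 4 (+)-menthol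
Product: 6 (5S)-3-methyl-5-[(1S,2R,5S)-menthyloxy]furan-2(5H)-one, via (5R)-acetal epimer 5 (not isolated)
Conditions: TsOH·H2O (cat.), toluene, reflux, Dean–Stark trap; crystallisation from hexane, mother liquor re-equilibrated with TsOH
Reagents that add atoms: none
Why: Acid-catalysed acetalisation of the lactol (pseudo-ester formation). The two C5 epimers interconvert through the oxocarbenium ion, so crystallisation of the (5S) epimer with acid recycling of the mother liquor should funnel the material into one diastereomer, as is known for the 5-menthyloxyfuranone that lacks the methyl group. (+)-Menthol is chosen because attack anti to the alkoxy group of its (5S) acetal leads to 4R,5S in the target.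

Step 3
Reactants: 7 pent-1-en-3-one
Product: 8 (Z)-3-(trimethylsilyloxy)penta-1,3-diene
Conditions: TMSCl, Et3N, DMF, 80 °C
Reagents that add atoms: chlorotrimethylsilane, C[Si](C)(C)Cl
Why: O-Silylation under equilibrating amine conditions (soft enolisation); only the ethyl CH2 can enolise, and the Z enol ether (methyl cis to oxygen, outside the diene) is the favoured isomer and the one that can reach the s-cis conformation.

Step 4
Reactants: 6 (5S)-3-methyl-5-[(1S,2R,5S)-menthyloxy]furan-2(5H)-one; 8 (Z)-3-(trimethylsilyloxy)penta-1,3-diene
Product: 9 cis-fused lactone acetal of the ring A silyl enol ether (C1(OTMS)=C2; C4-CH3, C5-H and C10-H all β; C20 α; C6 menthyloxy trans to C10)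
Conditions: 8 (3 equiv), 2,6-di-tert-butyl-4-methylphenol (trace), toluene, 150 °C, sealed tube
Reagents that add atoms: none
Why: A concerted but asynchronous, normal-electron-demand [4+2] cycloaddition between the electron-rich 2-silyloxydiene and the butenolide C4=C5 bond; the closest known class is the thermal Diels–Alder reaction of 5-alkoxyfuran-2(5H)-ones with oxygenated dienes. Ring A closes by intermolecular suprafacial addition that forms C5–C10 (the more advanced bond, enol-ether β-carbon onto the lactone β-carbon) and C3–C4 in one kinetic event. Regiochemistry: the silyloxy group makes the methyl-bearing terminus the nucleophilic one and the lactone carbonyl makes C5 the electrophilic one, so the C1 oxygen ends 1,4 to C19; the terminal methyl opposes this only weakly. C4 and C5: the cis geometry of the ring alkene is transferred, so C19 and C6 stay cis, and the diene approaches the face opposite the menthyloxy group on the acetal carbon (future C6), which fixes both centres in the sense that becomes 4R,5S of the target. C10: the Z diene and an endo placement of the lactone carbonyl should put C20 cis to C6, but this centre is planarised in step 6, so its outcome is immaterial. The one real demand is reactivity, because the α-methyl group slows the dienophile; heat in a sealed vessel with excess diene and a radical inhibitor is chosen so that the acid-labile silyl enol ether and acetal never meet a Lewis acid.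

Step 5
Reactants: 9 cis-fused lactone acetal of the ring A silyl enol ether
Product: 10 ring A enone lactone acetal (C1=O, C2=C3; other centres as in 9)
Conditions: Pd(OAc)2 (10 mol %), O2 (1 atm), DMSO, 25 °C
Reagents that add atoms: none
Why: Saegusa–Ito oxidation: the silyl enol ether hands the C1 enolate to divalent palladium, β-hydride loss from C3 gives the C2=C3 enone, and O2 returns zerovalent palladium to the cycle. Because C4 is quaternary the enone has no γ-hydrogen, so C10–H becomes the only acidic hydrogen for step 6.

Step 6
Reactants: 10 ring A enone lactone acetal
Product: 12 C10-allyl enone lactone acetal (allyl β; C20 α), via lithium dienolate 11 (not isolated)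
Conditions: LiN(iPr)2, THF, −78 °C; allyl bromide, DMPU, −78 → 0 °C
Reagents that add atoms: allyl bromide, C=CCBr
Why: Kinetic α′-deprotonation gives the cross-conjugated lithium dienolate 11, which is C-allylated (SN2) on the convex face, anti to the lactone carbons C6 and C19, so the allyl group (C9, C8, C7) goes β and C20 stays α; this sets quaternary C10 in the 10S sense. Regiochemistry is not in question because C10–H is the only enolisable hydrogen (C4 is quaternary and C2 is vinylic).

Step 7
Reactants: 12 C10-allyl enone lactone acetal
Product: 13 C10-acetonyl enone lactone acetal (C8 methyl ketone)
Conditions: PdCl2 (10 mol %), CuCl (30 mol %), O2 (1 atm), DMF/H2O 7:1, 25 °C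
Reagents that add atoms: water, O
Why: Wacker oxidation: Markovnikov hydroxypalladation of the terminal alkene and β-hydride loss give the C8 methyl ketone; the conjugated alkene and the acyl acetal are not attacked under these conditions.

Step 8
Reactants: 13 C10-acetonyl enone lactone acetal
Product: 16 methyl 1,8-dioxo-11,12,13,14,15,16,17-heptanorlabda-2,6-dien-19-oate (trans-fused bis-enone; 5-H β; C20 α), via aldehyde ester 14 (not isolated), via aldol 15 (not isolated)
Conditions: NaOMe (0.3 equiv), MeOH, 0 → 40 °C
Reagents that add atoms: methanol, CO
Why: Methoxide opens the acyl acetal at the lactone carbonyl (transesterification), the hemiacetal anion expels mentholate and frees the C6 aldehyde, and the C7 enolate of the methyl ketone closes ring B by intramolecular aldol addition and E1cB dehydration (Robinson-type closure of a 1,5-keto aldehyde). C9 (β on C10) and C6 (α on C5) are trans-diequatorial, so the ring fusion is trans; C5 is flanked by two quaternary carbons and should enolise more slowly than the ring closes.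

Step 9
Reactants: 17 3-methylpenta-1,4-dien-3-ol
Product: 18 (E)-5-bromo-3-methylpenta-1,3-diene
Conditions: 48% aq HBr, 0 °C; pentane extraction, used at once
Reagents that add atoms: hydrogen bromide, Br
Why: Ionisation to the symmetrical 3-methylpentadienyl cation and capture by bromide at a terminus (SN1′ allylic transposition) gives the conjugated primary bromide; the E isomer is expected to predominate and to be enriched by bromide-mediated equilibration. Any Z isomer carried into step 10 is removed there on AgNO3-impregnated silica.

Step 10
Reactants: 16 trans-fused bis-enone; 18 (E)-5-bromo-3-methylpenta-1,3-diene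
Product: 20 methyl 9-epi-1,8-dioxo-17-norlabda-2,6,12E,14-tetraen-19-oate (C9 chain β and axial), via lithium dienolate 19 (not isolated)
Conditions: LiN(iPr)2 (1.05 equiv), THF, −78 °C; 18, DMPU, −78 → −20 °C
Reagents that add atoms: none
Why: Kinetic α′-deprotonation of an enone by a lithium amide: the C1 enone has no enolisable position and C9–H2 is the only α′ site of the C8 enone, while the tertiary γ-hydrogen at C5, flanked by two quaternary carbons, should be left alone under these irreversible conditions. The cross-conjugated dienolate 19 is C-alkylated by the allylic bromide, and attack at either terminus of its pentadienyl unit gives the same constitution. The electrophile enters along the axial path anti to the axial C20 methyl, on the β face, so the chain is axial and C9 has the wrong configuration at this stage.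

Step 11
Reactants: 20 9-epi alkylated bis-enone
Product: 22 methyl 9-epi-1,8-dioxo-17-norlabda-12E,14-dien-19-oate (C9 chain still β and axial), via 9-epi bis(silyl enol ether) 21 (not isolated)
Conditions: [(Ph3P)CuH]6 (5 mol %), PhMe2SiH, toluene, 25 °C; then 1 M HCl, THF, 0 °C
Reagents that add atoms: none
Why: Copper hydride conjugate reduction: hydride adds to C3 and C6 of the two enones and silyl transfer gives the bis(silyl enol ether) 21 while regenerating Cu–H; the unpolarised diene and the ester are not reduced. The enol ethers lie toward C2 and C7, so C9 is not touched, and cold dilute acid releases the diketone.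

Step 12
Reactants: 22 methyl 9-epi-1,8-dioxo-17-norlabda-12E,14-dien-19-oate
Product: 24 methyl 1,8-dioxo-17-norlabda-12E,14-dien-19-oate (C9 chain α and equatorial; 9-H β), via sodium enolate 23 (not isolated)
Conditions: NaOMe (0.2 equiv), MeOH, 25 → 50 °C
Reagents that add atoms: none
Why: Base-mediated epimerisation of a ketone α-stereocentre under thermodynamic control: reversible enolisation of the C8 ketone toward C9 passes through enolate 23, and reprotonation moves the chain to the equatorial α position, where it loses the syn-axial contacts with 5-H and 7-H; axial protonation of 23 anti to the C20 methyl leads to the same epimer, so the kinetic and thermodynamic preferences should agree and set 9S. No γ-position competes now that the ring double bonds are gone, the C1 ketone can enolise only harmlessly toward C2, and methoxide in methanol leaves the methyl ester unchanged.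

Step 13
Reactants: 24 methyl 1,8-dioxo-17-norlabda-12E,14-dien-19-oate
Product: 25 methyl 1-oxolabda-8(17),12E,14-trien-19-oate
Conditions: Zn, CH2Br2, TiCl4, THF/CH2Cl2, 0 → 25 °C
Reagents that add atoms: dibromomethane, BrCBr
Why: Takai–Lombardo methylenation with the non-basic zinc/titanium methylene reagent; the C8 carbonyl (α-tertiary) should react well before the C1 carbonyl, which is neopentylic, flanked by the axial C20 methyl and peri to C11. The absence of base protects C9, and the ester is inert to this reagent.

Step 14
Reactants: 25 methyl 1-oxolabda-8(17),12E,14-trien-19-oate
Product: 26 methyl (1S)-1-hydroxylabda-8(17),12E,14-trien-19-oate (1-OH α and equatorial)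
Conditions: NaBH4, MeOH, 0 °C
Reagents that add atoms: none
Why: Borohydride attacks C1 along the axial path on the β face, anti to the axial C20 methyl, and gives the equatorial α alcohol cis to C20, the usual course for 1-decalones with an adjacent angular methyl group; this sets C1. The hindered methyl ester and the alkenes are untouched.

Step 15
Reactants: 26 methyl (1S)-1-hydroxylabda-8(17),12E,14-trien-19-oate
Product: 27 methyl (1S,4R,5S,9R,10S)-1-acetoxylabda-8(17),12E,14-trien-19-oate (target)
Conditions: Ac2O, 4-(dimethylamino)pyridine (cat.), pyridine, CH2Cl2, 25 °C
Reagents that add atoms: acetic anhydride, CC(=O)OC(C)=O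
Why: Nucleophile-catalysed acylation of the secondary alcohol with retention at C1; the mild conditions leave the diene, the exocyclic alkene and the methyl ester unchanged.

## Compound list

1 | 3-methylfuran-2-carboxylic acid | Cc1ccoc1C(=O)O | starting material
2 | 2,5-endoperoxide of 1 | CC1=CC2OOC1(O2)C(=O)O | intermediate
3 | 5-hydroxy-3-methylfuran-2(5H)-one (racemic) | CC1=CC(O)OC1=O | intermediate
4 | (+)-menthol, (1S,2R,5S) | C[C@H]1CC[C@@H]([C@H](C1)O)C(C)C | starting material
5 | (5R)-3-methyl-5-[(1S,2R,5S)-menthyloxy]furan-2(5H)-one | CC1=C[C@H](O[C@H]2C[C@@H](C)CC[C@@H]2C(C)C)OC1=O | intermediate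
6 | (5S)-3-methyl-5-[(1S,2R,5S)-menthyloxy]furan-2(5H)-one | CC1=C[C@@H](O[C@H]2C[C@@H](C)CC[C@@H]2C(C)C)OC1=O | intermediate
7 | pent-1-en-3-one | CCC(=O)C=C | starting material
8 | (Z)-3-(trimethylsilyloxy)penta-1,3-diene | C=C/C(O[Si](C)(C)C)=C/C | intermediate
9 | cis-fused lactone acetal of the ring A silyl enol ether | C[C@H]1C(O[Si](C)(C)C)=CC[C@@]2(C)C(=O)O[C@H](O[C@H]3C[C@@H](C)CC[C@@H]3C(C)C)[C@@H]12 | intermediate
10 | ring A enone lactone acetal | C[C@H]1C(=O)C=C[C@@]2(C)C(=O)O[C@H](O[C@H]3C[C@@H](C)CC[C@@H]3C(C)C)[C@@H]12 | intermediate
11 | lithium dienolate of 10 (C1(OLi)=C10) | CC1=C(O[Li])C=C[C@@]2(C)C(=O)O[C@H](O[C@H]3C[C@@H](C)CC[C@@H]3C(C)C)[C@@H]12 | intermediate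
12 | C10-allyl enone lactone acetal | C[C@@]1(CC=C)C(=O)C=C[C@@]2(C)C(=O)O[C@H](O[C@H]3C[C@@H](C)CC[C@@H]3C(C)C)[C@@H]12 | intermediate
13 | C10-acetonyl enone lactone acetal | C[C@@]1(CC(C)=O)C(=O)C=C[C@@]2(C)C(=O)O[C@H](O[C@H]3C[C@@H](C)CC[C@@H]3C(C)C)[C@@H]12 | intermediate
14 | ring A methyl ester aldehyde (C19 ester, C6 aldehyde, C8 methyl ketone) | C[C@@]1(CC(C)=O)C(=O)C=C[C@@](C)(C(=O)OC)[C@H]1C=O | intermediate
15 | C6 aldol (ring B closed, C6 epimers) | C[C@]12CC(=O)CC(O)[C@@H]1[C@](C)(C(=O)OC)C=CC2=O | intermediate
16 | methyl 1,8-dioxo-11,12,13,14,15,16,17-heptanorlabda-2,6-dien-19-oate | C[C@]12CC(=O)C=C[C@@H]1[C@](C)(C(=O)OC)C=CC2=O | intermediate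
17 | 3-methylpenta-1,4-dien-3-ol | C=CC(C)(O)C=C | starting material
18 | (E)-5-bromo-3-methylpenta-1,3-diene | BrC/C=C(C)/C=C | intermediate
19 | lithium dienolate of 16 (C8(OLi)=C9) | C[C@]12C=C(O[Li])C=C[C@@H]1[C@](C)(C(=O)OC)C=CC2=O | intermediate
20 | methyl 9-epi-1,8-dioxo-17-norlabda-2,6,12E,14-tetraen-19-oate | C[C@]12[C@@H](C/C=C(C)/C=C)C(=O)C=C[C@@H]1[C@](C)(C(=O)OC)C=CC2=O | intermediate
21 | 9-epi bis(dimethylphenylsilyl) enol ether (C1=C2 and C7=C8) | C[C@]12[C@@H](C/C=C(C)/C=C)C(O[Si](C)(C)c3ccccc3)=CC[C@@H]1[C@](C)(C(=O)OC)CC=C2O[Si](C)(C)c4ccccc4 | intermediate
22 | methyl 9-epi-1,8-dioxo-17-norlabda-12E,14-dien-19-oate | C[C@]12[C@@H](C/C=C(C)/C=C)C(=O)CC[C@@H]1[C@](C)(C(=O)OC)CCC2=O | intermediate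
23 | sodium enolate of 22 and 24 (C8(ONa)=C9) | C[C@]12C(C/C=C(C)/C=C)=C(O[Na])CC[C@@H]1[C@](C)(C(=O)OC)CCC2=O | intermediate
24 | methyl 1,8-dioxo-17-norlabda-12E,14-dien-19-oate | C[C@]12[C@H](C/C=C(C)/C=C)C(=O)CC[C@@H]1[C@](C)(C(=O)OC)CCC2=O | intermediate
25 | methyl 1-oxolabda-8(17),12E,14-trien-19-oate | C[C@]12[C@H](C/C=C(C)/C=C)C(=C)CC[C@@H]1[C@](C)(C(=O)OC)CCC2=O | intermediate
26 | methyl (1S)-1-hydroxylabda-8(17),12E,14-trien-19-oate | C[C@]12[C@H](C/C=C(C)/C=C)C(=C)CC[C@@H]1[C@](C)(C(=O)OC)CC[C@@H]2O | intermediate
27 | methyl (1S,4R,5S,9R,10S)-1-acetoxylabda-8(17),12E,14-trien-19-oate | C=C/C(C)=C/C[C@@H]1C(=C)CC[C@H]2[C@@]1(C)[C@@H](OC(C)=O)CC[C@@]2(C)C(=O)OC | target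

## Step count and least certain steps

Total: 15 steps. Longest linear sequence: 13 steps (1 to 27 through steps 1, 2, 4–8 and 10–15); steps 3 and 9 are one-step branches.

Step 4 (key step). The most likely failure is a cycloaddition too slow to compete with desilylation or polymerisation of the diene, because the α-methyl group lowers the reactivity of the dienophile; forcing conditions could also erode regiocontrol. Fallback, from 6 and 8, returning at 9: a stepwise anionic annulation in place of the pericyclic step. MeLi cleaves the silyl ether of 8 to lithium (Z)-penta-1,3-dien-3-olate F1. F1 should add in a Michael sense to the β-carbon of 6 anti to the menthyloxy group, and the lactone enolate so formed closes ring A by a second, intramolecular Michael addition onto the vinyl ketone. Work-up gives the saturated C1 ketone of the adduct F2 as a mixture of C10 epimers. Kinetic enolisation of F2 toward C2 with LiN(iPr)2 and TMSCl returns the material to 9, accompanied by the C10 epimer of 9 F3. F3 passes through step 5 as the C10 epimer of 10 F4, and F4 converges with the main route at dienolate 11, where C10 is planar.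

Step 6. The risk is poor facial selectivity in forming the quaternary centre: the C4 methyl group also sits on the convex face and may shield C10 in the flattened dienolate, and some O-allylation is possible. Fallback, from 10, returning at 12: catalyst-controlled decarboxylative allylation. The dienolate from 10 is trapped on oxygen with allyl chloroformate as the allyl dienyl carbonate of 10 F5. The zerovalent palladium source Pd2(dba)3, with the enantiomer of the tert-butyl-PHOX ligand that matches the convex face, then ionises F5 with loss of CO2, and the allyl fragment recombines at C10 under ligand control to give 12.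

Step 8. The risk is epimerisation at C5 through the aldehyde enolate before ring closure, or aldol addition of the C7 enolate to the C1 carbonyl while the hindered lactone opens slowly. Fallback, from 13, returning at 16: an acid route that never exposes a free aldehyde to base. Aqueous CF3CO2H at 50 °C hydrolyses the acetal to the hydroxylactone from 13 F6 and releases menthol. Under the same conditions the enol of the methyl ketone condenses with the masked aldehyde of F6, and dehydration gives the enone carboxylic acid F7. K2CO3 and MeI in DMF then methylate the carboxylate of F7 (reversing any conjugate re-addition of the acid to C6) and give 16.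

Step 12. The risk is an equilibrium at C9 that is less one-sided than hoped, because the equatorial chain is gauche to C20 and eclipsed with the C8 carbonyl, or slow exchange of the hindered equatorial C9–H, so that conversion stalls and recycling of the axial epimer becomes laborious. Fallback, from 20, returning at 24: kinetic instead of thermodynamic control, exercised at the bis-enone stage, where C9 carries the only α′ hydrogen. LiN(iPr)2 in excess (THF, −78 → 0 °C) converts 20 into the lithium dienolate of 20 F8. F8 is protonated at −78 °C by 2,6-di-tert-butyl-4-methylphenol on the β face, anti to C20, to give the C9-inverted bis-enone F9. The copper hydride conditions of step 11 then take F9, by way of the bis(dimethylphenylsilyl) enol ether of 24 F10, to 24. The weak point of this reserve path is γ-deprotonation at C5, which is why it is not the first choice.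

Step 13. The risk is insufficient discrimination between the C8 and C1 carbonyls (double methylenation), or epimerisation at C9 induced by the Lewis acid. Fallback, from 24, returning at 25: a stepwise Peterson olefination in which selectivity is decided in a low-temperature addition that can be run with a deficiency of reagent. The cerium reagent from Me3SiCH2Li and CeCl3 (THF, −78 °C) adds to the less hindered C8 carbonyl without enolisation to give the C8 β-hydroxysilane of 24 F11. F11 is purified and then treated with KH in THF, which eliminates the silanolate and gives 25.

## Further compounds

F1 | step 4 | lithium (Z)-penta-1,3-dien-3-olate | C=C/C(O[Li])=C/C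
F2 | step 4 | saturated C1 ketone of the adduct (C10 epimers) | CC1C(=O)CC[C@@]2(C)C(=O)O[C@H](O[C@H]3C[C@@H](C)CC[C@@H]3C(C)C)[C@@H]12
F3 | step 4 | C10 epimer of 9 | C[C@@H]1C(O[Si](C)(C)C)=CC[C@@]2(C)C(=O)O[C@H](O[C@H]3C[C@@H](C)CC[C@@H]3C(C)C)[C@@H]12
F4 | step 4 | C10 epimer of 10 | C[C@@H]1C(=O)C=C[C@@]2(C)C(=O)O[C@H](O[C@H]3C[C@@H](C)CC[C@@H]3C(C)C)[C@@H]12
F5 | step 6 | allyl dienyl carbonate of 10 | CC1=C(OC(=O)OCC=C)C=C[C@@]2(C)C(=O)O[C@H](O[C@H]3C[C@@H](C)CC[C@@H]3C(C)C)[C@@H]12
F6 | step 8 | hydroxylactone from 13 (C6 lactol, epimers) | C[C@@]1(CC(C)=O)C(=O)C=C[C@@]2(C)C(=O)OC(O)[C@@H]12
F7 | step 8 | enone carboxylic acid (C19 acid of 16) | C[C@]12CC(=O)C=C[C@@H]1[C@](C)(C(=O)O)C=CC2=O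
F8 | step 12 | lithium dienolate of 20 (C8(OLi)=C9) | C[C@]12C(C/C=C(C)/C=C)=C(O[Li])C=C[C@@H]1[C@](C)(C(=O)OC)C=CC2=O
F9 | step 12 | C9-inverted bis-enone, methyl 1,8-dioxo-17-norlabda-2,6,12E,14-tetraen-19-oate | C[C@]12[C@H](C/C=C(C)/C=C)C(=O)C=C[C@@H]1[C@](C)(C(=O)OC)C=CC2=O
F10 | step 12 | bis(dimethylphenylsilyl) enol ether of 24 (C1=C2 and C7=C8) | C[C@]12[C@H](C/C=C(C)/C=C)C(O[Si](C)(C)c3ccccc3)=CC[C@@H]1[C@](C)(C(=O)OC)CC=C2O[Si](C)(C)c4ccccc4
F11 | step 13 | C8 β-hydroxysilane of 24 (C8 epimers) | C[C@]12[C@H](C/C=C(C)/C=C)C(O)(C[Si](C)(C)C)CC[C@@H]1[C@](C)(C(=O)OC)CCC2=O
A1 | alternative 1 | C1 (bromomethyl)dimethylsilyl ether of the Δ5(10)-octalin with C4 methyl/ester and C8 dioxolane | BrC[Si](C)(C)O[C@H]1CC[C@@](C)(C(=O)OC)C2=C1CC3(OCCO3)CC2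
A2 | alternative 1 | trans-decalin with siloxane bridging the C1 oxygen and C20 | C1C2(OCCO2)CC[C@H]3[C@]14C[Si](C)(C)O[C@H]4CC[C@@]3(C)C(=O)OC
A3 | alternative 2 | ten-membered 1,10-epoxide with ring-trans C4=C5 allylsilane and C8 silyl ether | C[C@@]12O[C@H]1CC/C(C[Si](C)(C)C)=C/CC[C@H](O[Si](C)(C)C(C)(C)C)C2
A4 | alternative 2 | trans-decalin-1-ol with C4 exocyclic methylene and C8 silyl ether | C1[C@@H](O[Si](C)(C)C(C)(C)C)CC[C@H]2[C@@]1(C)[C@@H](O)CCC2=C
A5 | alternative 3 | ring A keto enoate (C5 3-oxobutyl arm, C10 E-acrylate arm, C1 silyl ether) | COC(=O)/C=C/[C@]1(C)[C@@H](O[Si](C)(C)C(C)(C)C)CC[C@@](C)(C(=O)OC)[C@H]1CCC(C)=O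
A6 | alternative 3 | trans-decalin with C8 tertiary alcohol and C9 acetate arm | COC(=O)C[C@@H]1[C@@](C)(O)CC[C@H]2[C@@]1(C)[C@@H](O[Si](C)(C)C(C)(C)C)CC[C@@]2(C)C(=O)OC
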